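**Retrosynthetic overview**

1. Feature: in each iridoid unit C1 lies between N2 and C7a of the piperidine ring (N2, C1, C7a, C4a, C4, C3) and is also the benzylic carbon on C6 or C8 of catechin ring A. Without C1 the unit is a cis-fused 2-azabicyclo[3.3.0]octane that already carries C4, C4a, C7 and C7a.
2. Key disconnection, made twice: N2–C1 and C1–C7a, leading back to a protected catechin-6,8-dicarbaldehyde bis(tosylhydrazone) as a double carbene source and two molecules of the bicyclic N-methylamine (carbene, ammonium ylide, [1,2]-shift).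
3. Aldehyde carbons on ring A: (+)-catechin, pentabenzyl ether, 6,8-dibromide, bromine–lithium exchange and DMF.
4. Amine: cis,trans-nepetalactone, nepetalic acid, Curtius degradation of the C1 carboxyl to nitrogen on C7a, imine closure onto C3 with C4 set thermodynamically, reduction, N-methylation.
5. Ring order: pyrrolidine ring (step 6), both piperidine rings in one operation (step 8), debenzylation (step 9); rings A, B and C come from catechin.

Key step: step 8

Remark: iridoid atoms keep the cyclopenta[c]pyridine numbering of the target (C1, N2, C3, C4, C4a, C5, C6, C7, C7a) in every intermediate; nepetalic acid 10 is drawn as the C4 epimer that matches the target, but the main route does not depend on this because C4 is re-equilibrated in step 6.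

**Route**

Step 1
Reactants: 1 (+)-catechin
Product: 2 3,5,7,3',4'-penta-O-benzyl-(+)-catechin
Conditions: NaH (5.5 equiv), BnBr (5.5 equiv), n-Bu4NI (cat.), DMF, −40 °C → rt
Reagents that add atoms: benzyl bromide, BrCc1ccccc1
Why: Williamson ether synthesis benzylates the four phenoxides and then the C3 alkoxide; the cold aprotic medium should leave C2 and C3 untouched.

Step 2
Reactants: 2 penta-O-benzyl-(+)-catechin
Product: 3 6,8-dibromo-3,5,7,3',4'-penta-O-benzyl-(+)-catechin
Conditions: NBS (2.1 equiv), CH2Cl2, −20 °C → rt, dark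
Reagents that add atoms: N-bromosuccinimide, O=C1CCC(=O)N1Br
Why: electrophilic aromatic bromination should go to C6 and C8, the only free positions of the phloroglucinol-type ring A, which is far more nucleophilic than ring B.

Step 3
Reactants: 3 6,8-dibromide
Product: 6 3,5,7,3',4'-penta-O-benzyl-(+)-catechin-6,8-dicarbaldehyde, via 6,8-dilithio arene 4 (not isolated), via bis(lithium aminoalkoxide) 5 (not isolated)
Conditions: t-BuLi (4.3 equiv), THF, −78 °C; DMF (6 equiv), −78 → 0 °C; 1 M HCl
Reagents that add atoms: N,N-dimethylformamide, CN(C)C=O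
Why: double bromine–lithium exchange outruns benzylic deprotonation at −78 °C, and each aryllithium adds to DMF to give a tetrahedral alkoxide that releases the aldehyde only on acidic work-up (Bouveault formylation).

Step 4
Reactants: 6 dialdehyde; 7 tosylhydrazide (2.2 equiv)
Product: 8 penta-O-benzyl-(+)-catechin-6,8-dicarbaldehyde bis(N-tosylhydrazone), both C=N bonds E
Conditions: THF/EtOH, 50 °C
Reagents that add atoms: none
Why: condensation of each aldehyde with the hydrazide NH2 gives the E-tosylhydrazone without added acid, so the benzyl ethers are not at risk.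

Step 5
Reactants: 9 cis,trans-nepetalactone, (4aS,7S,7aR)
Product: 10 nepetalic acid, (1R,2R,5S)-5-methyl-2-[(2R)-1-oxopropan-2-yl]cyclopentane-1-carboxylic acid (in equilibrium with its lactol)
Conditions: 1 M NaOH, THF, rt; 2 M HCl to pH 2, 0 °C
Reagents that add atoms: water (as aqueous NaOH), O
Why: saponification of the enol lactone frees the C1 carboxylate and the C3 aldehyde after enol–aldehyde tautomerisation; the carboxylate resists α-deprotonation, so C7a, C4a and C7 stay as in 9.

Step 6
Reactants: 10 nepetalic acid
Product: 14 (3R,3aR,6S,6aR)-3,6-dimethyloctahydrocyclopenta[b]pyrrole, via acyl azide 11 (not isolated), via isocyanate 12 (not isolated), via cyclic imine 13 (not isolated)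
Conditions: DPPA (1.1 equiv), Et3N (1.2 equiv), toluene, 0 °C → rt, then 85 °C; 2 M HCl, THF, 60 °C; NaOH to pH 6–7, rt, 12 h; NaBH4, MeOH, 0 °C
Reagents that add atoms: diphenylphosphoryl azide, O=P(N=[N+]=[N-])(Oc1ccccc1)Oc1ccccc1
Why: Curtius rearrangement moves nitrogen onto C7a with retention, acidic hydrolysis of the isocyanate lets the amine condense with the C3 aldehyde to a five-membered imine, imine–enamine equilibration near neutral pH should place the C4 methyl group on the convex face of the cis-bicyclo[3.3.0] skeleton (trans to C5), and borohydride reduction of C=N creates no new stereocentre.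

Step 7
Reactants: 14 secondary amine
Product: 15 (3R,3aR,6S,6aR)-1,3,6-trimethyloctahydrocyclopenta[b]pyrrole (2,4,8-trimethyl-2-azabicyclo[3.3.0]octane)
Conditions: 37% aq. HCHO, HCO2H, 90 °C
Reagents that add atoms: formaldehyde, C=O
Why: Eschweiler–Clarke methylation stops cleanly at the tertiary amine and touches no stereocentre.

Step 8
Reactants: 8 bis(tosylhydrazone); 15 bicyclic N-methylamine (6 equiv)
Product: 19 penta-O-benzyl ether of the target, via disodium salt 16 (not isolated), via bis(diazo) compound 17 (not isolated), via bis(ammonium ylide) 18 (not isolated)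
Conditions: NaH (2.1 equiv), THF, 0 °C → rt; then 15, Cu(acac)2 (10 mol %), BnEt3NCl (20 mol %), 1,4-dioxane, 45 → 90 °C, salt added over 6 h
Reagents that add atoms: none
Why: Proposed new method: NaH converts each tosylhydrazone into its sodium salt, which loses sulfinate on warming to give the aryldiazomethane (Bamford–Stevens); Cu(acac)2 turns this into a copper carbene, the nitrogen lone pair of 15 adds to it from the convex face to give the benzylic ammonium ylide, and the ylide rearranges by a Stevens [1,2]-shift in which N–C7a homolyses to a secondary cyclopentyl radical and an α-amino-2,4,6-trialkoxybenzyl radical that recombine in the solvent cage at the carbene carbon, which thereby becomes C1. The closest known reaction type is the Stevens ring expansion of cyclic ammonium ylides formed from metal carbenes and tertiary amines, established when the migrating ring carbon is benzylic, allylic or α to a carbonyl group, or when an azetidinium ring opens, whereas migration of a plain secondary alkyl carbon from a pyrrolidinium ylide has not been shown. Each of the two piperidine rings is closed by ring enlargement: C1 is joined to N2 intermolecularly and then to C7a by intramolecular radical recombination, so a pyrrolidine becomes a six-membered ring without a separate cyclisation. C7a should keep its configuration because the two radical centres stay tethered through N2–C3–C4–C4a and collapse on the face that nitrogen has just left, and the new stereocentre C1 is controlled by the cis-fused bicycle, whose convex face takes the large aryl group anti to C7, which is the (1R) configuration of the target at both sites. The step needs C7a to migrate in preference to C3 and N-methyl, which the more stable secondary radical and the strain released from the bicyclo[3.3.0] ammonium should favour, and it needs the ylide to avoid the Sommelet–Hauser path, which is closed because both positions ortho to each benzylic carbon carry oxygen. Cu(acac)2 is used in place of Rh2(OAc)4, and the amine in sixfold excess, so that attack at nitrogen outruns 1,5 C–H insertion of the carbene into a neighbouring OCH2Ph group and the catalyst is not blocked by the amine.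

Step 9
Reactants: 19 penta-O-benzyl ether
Product: 20 target, 6,8-bis[(1R,4R,4aR,7S,7aR)-2,4,7-trimethyloctahydro-1H-cyclopenta[c]pyridin-1-yl]-(+)-catechin
Conditions: H2 (1 atm), Pd(OH)2/C, THF/MeOH, rt
Reagents that add atoms: none
Why: hydrogenolysis removes the five O-benzyl groups, while the chroman C2–O1 bond and the ring C1–N bonds (α-branched benzylic amines flanked by two ortho substituents) should be much slower to cleave under these mild neutral conditions.

**Compound list**

1 | (+)-catechin, (2R,3S) | O[C@H]1Cc2c(O)cc(O)cc2O[C@@H]1c1ccc(O)c(O)c1 | starting material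
2 | 3,5,7,3',4'-penta-O-benzyl-(+)-catechin | O(Cc1ccccc1)[C@H]2Cc3c(OCc4ccccc4)cc(OCc4ccccc4)cc3O[C@@H]2c5ccc(OCc6ccccc6)c(OCc6ccccc6)c5 | intermediate
3 | 6,8-dibromo-penta-O-benzyl-(+)-catechin | O(Cc1ccccc1)[C@H]2Cc3c(OCc4ccccc4)c(Br)c(OCc4ccccc4)c(Br)c3O[C@@H]2c5ccc(OCc6ccccc6)c(OCc6ccccc6)c5 | intermediate
4 | 6,8-dilithio-penta-O-benzylcatechin | O(Cc1ccccc1)[C@H]2Cc3c(OCc4ccccc4)c([Li])c(OCc4ccccc4)c([Li])c3O[C@@H]2c5ccc(OCc6ccccc6)c(OCc6ccccc6)c5 | intermediate
5 | bis(lithium dimethylamino-alkoxide) adduct of 4 with DMF (carbinol carbons undefined) | O(Cc1ccccc1)[C@H]2Cc3c(OCc4ccccc4)c(C([O-])N(C)C)c(OCc4ccccc4)c(C([O-])N(C)C)c3O[C@@H]2c5ccc(OCc6ccccc6)c(OCc6ccccc6)c5.[Li+].[Li+] | intermediate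
6 | penta-O-benzyl-(+)-catechin-6,8-dicarbaldehyde | O(Cc1ccccc1)[C@H]2Cc3c(OCc4ccccc4)c(C=O)c(OCc4ccccc4)c(C=O)c3O[C@@H]2c5ccc(OCc6ccccc6)c(OCc6ccccc6)c5 | intermediate
7 | tosylhydrazide (4-methylbenzenesulfonohydrazide) | Cc1ccc(cc1)S(=O)(=O)NN | starting material
8 | penta-O-benzyl-(+)-catechin-6,8-dicarbaldehyde bis(N-tosylhydrazone), E,E | O(Cc1ccccc1)[C@H]2Cc3c(OCc4ccccc4)c(/C=N/NS(=O)(=O)c4ccc(C)cc4)c(OCc4ccccc4)c(/C=N/NS(=O)(=O)c4ccc(C)cc4)c3O[C@@H]2c5ccc(OCc6ccccc6)c(OCc6ccccc6)c5 | intermediate
9 | cis,trans-nepetalactone, (4aS,7S,7aR) | C[C@H]1CC[C@H]2[C@@H]1C(=O)OC=C2C | starting material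
10 | nepetalic acid, (1R,2R,5S)-5-methyl-2-[(2R)-1-oxopropan-2-yl]cyclopentane-1-carboxylic acid | C[C@H]1CC[C@@H]([C@@H]1C(=O)O)[C@@H](C)C=O | intermediate
11 | nepetalic acid acyl azide | C[C@H]1CC[C@@H]([C@@H]1C(=O)N=[N+]=[N-])[C@@H](C)C=O | intermediate
12 | isocyanate on C7a, 2-(2-isocyanato-3-methylcyclopentyl)propanal | C[C@H]1CC[C@@H]([C@@H]1N=C=O)[C@@H](C)C=O | intermediate
13 | (3R,3aR,6S,6aR)-3,6-dimethyl-3,3a,4,5,6,6a-hexahydrocyclopenta[b]pyrrole (cyclic imine, methyl groups on the convex face) | N1=C[C@H](C)[C@H]2CC[C@H](C)[C@@H]12 | intermediate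
14 | (3R,3aR,6S,6aR)-3,6-dimethyloctahydrocyclopenta[b]pyrrole | N1C[C@H](C)[C@H]2CC[C@H](C)[C@@H]12 | intermediate
15 | (3R,3aR,6S,6aR)-1,3,6-trimethyloctahydrocyclopenta[b]pyrrole | CN1C[C@H](C)[C@H]2CC[C@H](C)[C@@H]12 | intermediate
16 | disodium salt of 8 | O(Cc1ccccc1)[C@H]2Cc3c(OCc4ccccc4)c(/C=N/[N-]S(=O)(=O)c4ccc(C)cc4)c(OCc4ccccc4)c(/C=N/[N-]S(=O)(=O)c4ccc(C)cc4)c3O[C@@H]2c5ccc(OCc6ccccc6)c(OCc6ccccc6)c5.[Na+].[Na+] | intermediate
17 | 6,8-bis(diazomethyl)-penta-O-benzyl-(+)-catechin | O(Cc1ccccc1)[C@H]2Cc3c(OCc4ccccc4)c(C=[N+]=[N-])c(OCc4ccccc4)c(C=[N+]=[N-])c3O[C@@H]2c5ccc(OCc6ccccc6)c(OCc6ccccc6)c5 | intermediate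
18 | bis(ammonium ylide), each benzylic carbanion on the convex face of the nitrogen of a unit of 15 | O(Cc1ccccc1)[C@H]2Cc3c(OCc4ccccc4)c([CH-][N@+]7(C)C[C@H](C)[C@H]8CC[C@H](C)[C@@H]78)c(OCc4ccccc4)c([CH-][N@+]7(C)C[C@H](C)[C@H]8CC[C@H](C)[C@@H]78)c3O[C@@H]2c5ccc(OCc6ccccc6)c(OCc6ccccc6)c5 | intermediate
19 | 3,5,7,3',4'-penta-O-benzyl-6,8-bis[(1R,4R,4aR,7S,7aR)-2,4,7-trimethyloctahydro-1H-cyclopenta[c]pyridin-1-yl]-(+)-catechin | O(Cc1ccccc1)[C@H]2Cc3c(OCc4ccccc4)c([C@H]7[C@H]8[C@H](CC[C@@H]8C)[C@@H](C)CN7C)c(OCc4ccccc4)c([C@H]7[C@H]8[C@H](CC[C@@H]8C)[C@@H](C)CN7C)c3O[C@@H]2c5ccc(OCc6ccccc6)c(OCc6ccccc6)c5 | intermediate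
20 | CNP0284716.2, 6,8-bis[(1R,4R,4aR,7S,7aR)-2,4,7-trimethyloctahydro-1H-cyclopenta[c]pyridin-1-yl]-(+)-catechin | C[C@H]1CN(C)[C@@H](c2c(O)c3c(c([C@H]4[C@H]5[C@H](CC[C@@H]5C)[C@@H](C)CN4C)c2O)O[C@H](c2ccc(O)c(O)c2)[C@@H](O)C3)[C@H]2[C@@H]1CC[C@@H]2C | target

**Step count and risks**

Total step count: 9. Longest linear sequence: 6 steps (steps 1, 2, 3, 4, 8, 9 from (+)-catechin); the amine branch is steps 5–7.

Steps most likely to fail:

1. Step 8. The ylide has a C7–H syn to nitrogen, so intramolecular β-proton abstraction with ring opening to an N-benzylamine may be faster than migration of the unactivated C7a. The carbene may also dimerise, form azines or insert into a flanking OCH2Ph group. Escape of the radical pair from the cage would erode the configuration at C7a and C1, and the second ring expansion must succeed on an already crowded ring A. The fallback uses known chemistry and makes the aryl–C1 bonds by a phenolic Mannich reaction. It sets out from 10 and 1 and comes back to the route at 20. Nepetalic acid 10 is condensed with methylamine and reduced with NaBH(OAc)3, and the amino acid is lactamised by heating in toluene to (4R,4aR,7S,7aR)-2,4,7-trimethyloctahydro-1H-cyclopenta[c]pyridin-1-one F1, which is freed from any C4 epimer at this stage. Partial reduction with i-Bu2AlH at −78 °C and treatment with HCl gives the cyclic N-methyliminium chloride F2. F2 (2.5 equiv) and unprotected (+)-catechin 1 in buffered aqueous methanol (pH about 6, 40 °C) should undergo Mannich addition of ring A at C6 and C8 to the iminium carbon from the convex face, under reversible and therefore thermodynamic control, to give 20 directly.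

2. Step 6. Activation of the carboxyl group may be diverted by the ring-closed lactol form of 10 or by re-closure to the enol lactone. The amino aldehyde may oligomerise before the imine is reduced, and equilibration at C4 may be incomplete. The fallback installs nitrogen by a Hofmann rearrangement with C3 at the alcohol level. It sets out from 10 and comes back at 15, so step 7 is also bypassed. NaBH4 in aqueous NaOH followed by acidification reduces the aldehyde and lactonises the hydroxy acid to (4R,4aR,7S,7aR)-4,7-dimethylhexahydrocyclopenta[c]pyran-1(3H)-one F3. Ammonia in methanol (sealed tube, 60 °C) opens it to the hydroxy amide F4. PhI(OAc)2 in methanol gives the methyl carbamate F5 with retention at C7a. LiAlH4 in THF reduces the carbamate to the N-methylamino alcohol F6. Mitsunobu cyclodehydration (PPh3, diisopropyl azodicarboxylate, THF) closes nitrogen onto C3 to give 15. This path takes C4 from 10 without re-equilibration, so it depends on the epimeric purity of 10 at C4.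

3. Step 3. The second bromine–lithium exchange on an already lithiated, electron-rich ring may be incomplete, and protonation or benzylic metalation of an O-benzyl group may then give monoaldehyde or debrominated material. The fallback replaces organolithium chemistry by palladium-catalysed reductive carbonylation. It sets out from 3 and comes back at 6: Pd(OAc)2 with di(1-adamantyl)-n-butylphosphine, CO/H2 (1:1, 5 bar), TMEDA, toluene, 100 °C should convert both aryl bromides into aldehydes in one operation without new intermediates.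

**Further compounds**

F1 | step 8 | (4R,4aR,7S,7aR)-2,4,7-trimethyloctahydro-1H-cyclopenta[c]pyridin-1-one | C[C@H]1CN(C)C(=O)[C@H]2[C@@H]1CC[C@@H]2C
F2 | step 8 | (4R,4aR,7S,7aR)-2,4,7-trimethyl-4,4a,5,6,7,7a-hexahydro-3H-cyclopenta[c]pyridin-2-ium chloride | C[C@H]1C[N+](C)=C[C@H]2[C@@H]1CC[C@@H]2C.[Cl-]
F3 | step 6 | (4R,4aR,7S,7aR)-4,7-dimethylhexahydrocyclopenta[c]pyran-1(3H)-one | C[C@H]1CC[C@H]2[C@@H]1C(=O)OC[C@@H]2C
F4 | step 6 | (1R,2R,5S)-2-[(2R)-1-hydroxypropan-2-yl]-5-methylcyclopentane-1-carboxamide | C[C@H]1CC[C@@H]([C@@H]1C(N)=O)[C@@H](C)CO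
F5 | step 6 | methyl N-{(1R,2R,5S)-2-[(2R)-1-hydroxypropan-2-yl]-5-methylcyclopentyl}carbamate | C[C@H]1CC[C@@H]([C@@H]1NC(=O)OC)[C@@H](C)CO
F6 | step 6 | (2R)-2-[(1R,2R,3S)-3-methyl-2-(methylamino)cyclopentyl]propan-1-ol | C[C@H]1CC[C@@H]([C@@H]1NC)[C@@H](C)CO
F0 | step 3 | none | none
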